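## The problem

The target 17 is a C25 terpenoid. A trans-fused 4,4,10-trimethyldecalin (rings A and B) carries a tetrasubstituted C8=C9 alkene, and C9 bears a chain C11–C15 with C16 as a hydroxymethyl branch on C13. The chain ends in a (Z)-configured 4-methyl-γ-ylidenebutenolide (atoms O1′, C2′–C5′).

Only two stereocentres remain, C5 (S) and the quaternary C10 (S). Both are remote from every heteroatom, so no resident group can set them. One enantioselective event must fix them together, and the trans ring fusion is then a matter of relative control.

Three alkenes need attention: the 13E geometry of the trisubstituted allylic alcohol, the Z geometry of the enol-lactone alkene C15=C5′, and the position of the ring alkene at C8=C9 and not at C7=C8 or C8=C17.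

The dienyl enol lactone is the fragile part. Hydride, strong base, nucleophiles and light all threaten it, and the allylic alcohol beside it rules out strong acid at the end. Both should therefore appear in the last two steps. The tetrasubstituted alkene tolerates most reagents once formed but can migrate under protic acid.

A short route is possible because C1–C10, with the methyl groups on C4, C8 and C10, are exactly a head-to-tail farnesyl chain. In addition, C11–C13 can end as a carboxyl group three carbons from C9, placed to trap a cation at C8.

## Retrosynthesis

**C13–C16 and C14–H.** Target 17 is taken as the product of a syn hydro-hydroxymethylation of the internal alkyne of enyne 16. Stepwise ways to the trisubstituted alkene (olefination at C13, or conjugate addition to an ynoate) need a protecting group on O16 and a separate butenolide synthesis afterwards. This cut adds the only hydroxyl last, and the syn course of the addition sets 13E. Enyne 16 has no hydroxyl and one alkene geometry fewer. The forward reaction must put carbon on C13 and hydrogen on C14 and must spare the enol lactone; the conjugated C15=C5′ alkene is there to steer the metal to C14.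

**C14–C15.** Cutting this sp–sp² bond divides 16 into the terpenoid alkyne 10 and the five-carbon bromide 15. The lactone is then made off the main line and joined in one step. Building it on the chain would add linear steps on the valuable decalin. The coupling must keep the Z geometry of 15 and run near room temperature with a mild base.

**O1′–C5′ of bromide 15.** Opening the lactone gives the (Z)-bromoenynoic acid 14. A halolactonisation of the unbrominated acid would put bromine on the wrong side, whereas anti addition of O and H across the bromoalkyne of 14 gives the Z bromide. Acid 14 comes from alcohol 12 by oxidation, and 12 from the commercial enynol 11 by alkyne bromination. The Z alkene of 11, which holds carboxyl and alkyne cis, must survive the oxidation.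

**C13≡C14.** Alkyne 10 is cut back by one carbon to aldehyde 9 and from there to methyl ester 8. The carboxyl carbon of 8 is C13 of the target, so no carbon is wasted. The homologation has no α-stereocentre to respect.

**C8–O reconnection.** Ester 8 is traced to the tertiary lactone 7 (ambreinolide). The lactone holds C8 as a tertiary ester, so the C8=C9 alkene can be released under equilibrating acid and not by random proton loss during ring formation. The price is two stereocentres (C8, C9) that are made and later removed. The forward step needs acid strong enough to ionise C8–O and long enough to reach the most substituted alkene.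

**C4–C5, C9–C10 and C8–O.** These three bonds are cut in one operation, and 7 unfolds to the acyclic farnesylacetic acid 6. This is the largest simplification of the plan: three rings and four stereocentres go back to an achiral triene acid. The forward reaction must start at the terminal alkene only, run through both alkenes and deliver one enantiomer.

**C11–C12.** Acid 6 is a malonic ester product. The diester 4 (via diacid 5) comes from farnesyl bromide 2 and diethyl malonate 3, and 2 from (2E,6E)-farnesol 1. This keeps the E,E geometry of the commercial alcohol, which a rearrangement route from a tertiary allylic alcohol would not guarantee.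

## Roads not taken

**Alternative 1:** Cut C5–C10 and C6–C7, so that ring B forms in an intramolecular Diels–Alder reaction and ring A is the tether. In the forward step the trienal A2, activated as an iminium ion by a chiral imidazolidinone salt, would cyclise to the aldehyde A1.

- Merits: the catalyst is metal-free and used in catalytic amount. The pericyclic mechanism fixes the alkene at C8=C9 with no isomer question. Here it is better than the chosen plan, which depends on acid equilibration.
- Weak points: the diene terminus C10 is fully substituted and its methyl group points into the s-cis diene, so the reactive conformer is disfavoured while a quaternary centre must form. The dienophile carbon C5 sits next to the quaternary C4. The stereodefined tetrasubstituted alkene of A2 is itself a synthetic problem. A1 carries a formyl group on C6 that the target lacks; it must be excised (Tsuji–Wilkinson decarbonylation with RhCl(PPh3)3). The chain then still has to grow from C12.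
- Comparison: the chosen plan reaches the same bicycle from farnesol in four steps with every carbon retained. Against the better alkene regiocontrol of Alternative 1 it sets the thermodynamic preference for the tetrasubstituted alkene and a separate dehydration route as back-up.

**Alternative 2:** Cut C2′–C3′ and C2′–O1′, so that the lactone carbonyl comes from carbon monoxide. The (Z)-β-iodoenone A4 would undergo palladium-catalysed carbonylation, and the enol oxygen would capture the acylpalladium to give the silyl ether A3.

- Merits: the lactone is made last under mild conditions. O16 and the 13E alkene are in place beforehand, so no regiochemical question arises at C13/C14 and no nickel chemistry meets the finished lactone. In this respect it is safer than the chosen last step.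
- Weak points: it is an endgame only and does not address C5 and C10. A4 is a β,γ-unsaturated ketone with a doubly activated C15 methylene, liable to slip into conjugation under the amine base. Its (Z)-iodoenone can isomerise. A4 needs a longer linear sequence on the decalin, and A3 needs a final desilylation next to the enol lactone.
- Comparison: the chosen plan offers convergence (15 is made in three steps off the main line), no protecting group and fewer steps. Its regiochemical risk in the last step is covered by a fallback.

**Alternative 3:** Cut C8–C17 and C9–C11. In one flask the bromo enol triflate A6 would first be methylated at C–Br with a methylzinc reagent (Negishi coupling) and then coupled at C–OTf with the B-alkyl borane A7 (Suzuki coupling) to give the diene A5.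

- Merits: the position of the tetrasubstituted alkene is unambiguous. The side chain arrives with O16 and the 13E geometry already set. The decalin would come from an enantiopure annulation product whose optical purity is more secure than that of an acid-induced polyene cyclisation. In these three respects it is as good as or better than the chosen plan.
- Weak points: the C9 triflate lies between the quaternary C10 and the substituted C8, and sp²–sp³ coupling at such a site is slow and competes with β-hydride elimination. The Br/OTf selectivity must be complete in one flask. A6 needs a multi-step preparation. A5 is still three or more steps (iododesilylation, coupling with a butenolide unit, desilylation) from the target.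
- Comparison: the chosen plan takes rings A and B and three methyl groups from farnesol in one step and is shorter overall. It accepts in exchange that the alkene position and the enantiomeric purity have to be earned (steps 4 and 5).

Key step: step 4

Assumption on numbering: labdane numbers are used for the decalin and chain (C1–C10 ring carbons, C11–C16 chain, C17 on C8, C20 on C10) and primed numbers for the butenolide.

Assumption on the chiral acid: the (R)-configured acid is taken to give the 5S,10S series, by analogy with its behaviour towards hydroxyl-terminated polyprenoids; the (S)-ligand would be used if the sense proved opposite.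

## Route

Step 1
Reactants: 1 (2E,6E)-farnesol
Product: 2 (2E,6E)-farnesyl bromide
Conditions: PBr3 (0.4 equiv), Et2O, −10 to 0 °C; used crude
Reagents that add atoms: phosphorus tribromide, BrP(Br)Br
Why: SN2-type bromination of the primary allylic alcohol through a phosphite ester; at low temperature in ether the 2E geometry should be kept and allylic transposition should stay minor.

Step 2
Reactants: 2 (2E,6E)-farnesyl bromide; 3 diethyl malonate
Product: 4 diethyl 2-[(2E,6E)-3,7,11-trimethyldodeca-2,6,10-trien-1-yl]malonate
Conditions: 3 (2.5 equiv), NaH, THF, 0 °C; then 2, 0 °C to rt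
Reagents that add atoms: none
Why: Malonic ester alkylation; the soft sodium enolate should attack the primary allylic bromide by SN2 at C1, excess 3 suppresses dialkylation, and the E,E geometry is not touched.

Step 3
Reactants: 4 diethyl 2-[(2E,6E)-3,7,11-trimethyldodeca-2,6,10-trien-1-yl]malonate
Product: 6 (4E,8E)-5,9,13-trimethyltetradeca-4,8,12-trienoic acid (farnesylacetic acid), via farnesylmalonic acid 5 (not isolated)
Conditions: KOH, EtOH/H2O, reflux; cold dil. HCl to pH 2, extraction; crude diacid in pyridine, reflux
Reagents that add atoms: potassium hydroxide, [K+].[OH-]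
Why: Saponification followed by thermal decarboxylation of the 1,3-diacid through its six-membered transition state (malonic ester synthesis); the trisubstituted alkenes tolerate hydroxide and brief cold dilute acid.

Step 4
Reactants: 6 (4E,8E)-5,9,13-trimethyltetradeca-4,8,12-trienoic acid
Product: 7 ambreinolide, (5S,8R,9R,10S)-8α,13-epoxy-14,15,16-trinorlabdan-13-one
Conditions: (R)-2-benzyloxy-2'-hydroxy-1,1'-binaphthyl (2.2 equiv), SnCl4 (2.0 equiv), toluene, −78 °C; then 6, −78 °C, 1–3 d; aq. NaHCO3
Reagents that add atoms: none
Why: Enantioselective cation–olefin polycyclisation: the phenolic proton of the binaphthol, acidified by coordination to SnCl4, is delivered to C3 of the terminal alkene (Markovnikov, tertiary C4 cation) inside a chiral ion pair, and the chain reacts in a chair–chair fold. Ring A closes by 6-endo attack of the C5=C10 alkene on C4, ring B by 6-endo attack of the C8=C9 alkene on C10, and the carboxyl oxygen then captures the tertiary C8 cation to close the six-membered lactone (formally 6-endo with respect to C8=C9). The closest known reaction type is the cyclisation of polyprenyl alcohols, arenes and carboxylic acids by Lewis-acid-assisted chiral Brønsted acids, together with the achiral acid cyclisation of 6 to racemic 7. The absolute configuration at C5 and C10 follows from the enantioface of protonation fixed by the chiral acid, and their trans relation from anti addition across the E-configured C5=C10 alkene. C9 and C8 follow from anti addition across the E-configured C8=C9 alkene in the chair, which puts H-9 axial (α) and the lactone oxygen equatorial (8α). The step needs initiation at the terminal alkene only, which the greater accessibility of that alkene to the bulky acid at −78 °C should secure, and complete propagation, which the internal carboxyl nucleophile should secure. It also needs enantioselectivity, for which the preformed chiral acid is used in excess so that it outruns any achiral proton source formed from 6 and SnCl4. Since C8 and C9 are erased in step 5, a 9-epimeric lactone or bicyclic olefinic acids from early proton loss should converge on 8.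

Step 5
Reactants: 7 ambreinolide
Product: 8 methyl 14,15,16-trinorlabd-8-en-13-oate
Conditions: conc. H2SO4 (0.5 equiv), MeOH, reflux, to constant isomer composition; chromatography on AgNO3-impregnated silica
Reagents that add atoms: methanol, CO
Why: Acid ionises the tertiary C8–O bond (alkyl–oxygen cleavage), the acid is esterified (Fischer esterification) and the C8 cation loses a proton (E1); reversible reprotonation should funnel the Δ7 and exocyclic isomers to the tetrasubstituted Δ8 alkene, removing C8 and C9 as stereocentres while C5 and C10 are untouched.

Step 6
Reactants: 8 methyl 14,15,16-trinorlabd-8-en-13-oate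
Product: 9 14,15,16-trinorlabd-8-en-13-al
Conditions: i-Bu2AlH (1.1 equiv), CH2Cl2, −78 °C; aq. potassium sodium tartrate
Reagents that add atoms: none
Why: Partial reduction of the ester at −78 °C should stop at the aluminium hemiacetal, which releases the aldehyde on work-up; the tetrasubstituted alkene is inert to the hydride.

Step 7
Reactants: 9 14,15,16-trinorlabd-8-en-13-al
Product: 10 15,16-dinorlabd-8-en-13-yne
Conditions: dimethyl (1-diazo-2-oxopropyl)phosphonate, K2CO3, MeOH, 0 °C to rt
Reagents that add atoms: dimethyl (1-diazo-2-oxopropyl)phosphonate, CC(=O)C(=[N+]=[N-])P(=O)(OC)OC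
Why: Ohira–Bestmann homologation: methanolysis gives dimethyl (diazomethyl)phosphonate, which adds to the aldehyde in Horner–Wadsworth–Emmons fashion, and loss of N2 with 1,2-hydride shift of the alkylidene carbene delivers the terminal alkyne (C14) under mild base with no α-stereocentre at risk.

Step 8
Reactants: 11 (Z)-3-methylpent-2-en-4-yn-1-ol
Product: 12 (Z)-5-bromo-3-methylpent-2-en-4-yn-1-ol
Conditions: N-bromosuccinimide, AgNO3 (10 mol%), acetone, rt, dark
Reagents that add atoms: N-bromosuccinimide, O=C1CCC(=O)N1Br
Why: Silver-catalysed electrophilic bromination of the terminal alkyne through its silver acetylide; the allylic alcohol and the Z alkene should be unaffected under these neutral conditions.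

Step 9
Reactants: 12 (Z)-5-bromo-3-methylpent-2-en-4-yn-1-ol
Product: 14 (Z)-5-bromo-3-methylpent-2-en-4-ynoic acid, via bromoenynal 13 (not isolated)
Conditions: CrO3, H2SO4, H2O, acetone, 0 °C
Reagents that add atoms: water, O
Why: Jones oxidation of the primary allylic alcohol through the aldehyde and its hydrate; short contact at 0 °C should keep the Z geometry needed for ring closure, and the bromoalkyne is stable to chromic acid.

Step 10
Reactants: 14 (Z)-5-bromo-3-methylpent-2-en-4-ynoic acid
Product: 15 (Z)-5-(bromomethylene)-4-methylfuran-2(5H)-one
Conditions: AgNO3 (10 mol%), acetone, rt, dark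
Reagents that add atoms: none
Why: Silver-catalysed cycloisomerisation of a (Z)-2-en-4-ynoic acid: 5-exo-dig anti attack of the carboxyl oxygen on the silver-bound alkyne and protodemetalation place H trans and Br cis to the ring oxygen, which is the Z bromide.

Step 11
Reactants: 10 15,16-dinorlabd-8-en-13-yne; 15 (Z)-5-(bromomethylene)-4-methylfuran-2(5H)-one
Product: 16 (Z)-4-methyl-5-{5-[(4aS,8aS)-2,5,5,8a-tetramethyl-3,4,4a,5,6,7,8,8a-octahydronaphthalen-1-yl]pent-2-yn-1-ylidene}furan-2(5H)-one
Conditions: PdCl2(PPh3)2 (5 mol%), CuI (10 mol%), Et3N (2 equiv), THF, rt, degassed, dark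
Reagents that add atoms: none
Why: Sonogashira coupling of the terminal alkyne with the alkenyl bromide; oxidative addition to zerovalent palladium and reductive elimination from divalent palladium proceed with retention, so the Z geometry of 15 should pass into 16, and room temperature with a tertiary amine should spare the enol lactone.

Step 12
Reactants: 16 (Z)-4-methyl-5-{5-[(4aS,8aS)-2,5,5,8a-tetramethyl-3,4,4a,5,6,7,8,8a-octahydronaphthalen-1-yl]pent-2-yn-1-ylidene}furan-2(5H)-one
Product: 17 (Z)-5-{(E)-3-(hydroxymethyl)-5-[(4aS,8aS)-2,5,5,8a-tetramethyl-3,4,4a,5,6,7,8,8a-octahydronaphthalen-1-yl]pent-2-en-1-ylidene}-4-methylfuran-2(5H)-one (target)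
Conditions: Ni(C8H12)2 (10 mol%), P(c-C5H9)3 (20 mol%), (CH2O)n (4 equiv), Et3B (2.5 equiv), toluene, rt to 40 °C, slow addition of 16; aq. NH4Cl
Reagents that add atoms: formaldehyde (from paraformaldehyde), C=O
Why: Nickel-catalysed reductive coupling of a 1,3-enyne with an aldehyde, here formaldehyde, with Et3B as reductant: oxidative cyclisation on zerovalent nickel should form C13–C16 at the alkyne carbon distal to the conjugated C15=C5′ alkene, which coordinates nickel, and ethyl transfer, β-hydride elimination and C–H reductive elimination deliver H to C14 syn to C16, giving 13E; the neutral conditions should leave the lactone intact and aqueous work-up frees the alcohol.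

## Compound list

1 | (2E,6E)-farnesol | CC(C)=CCC/C(C)=C/CC/C(C)=C/CO | starting material
2 | (2E,6E)-farnesyl bromide | CC(C)=CCC/C(C)=C/CC/C(C)=C/CBr | intermediate
3 | diethyl malonate | CCOC(=O)CC(=O)OCC | starting material
4 | diethyl 2-[(2E,6E)-3,7,11-trimethyldodeca-2,6,10-trien-1-yl]malonate | CC(C)=CCC/C(C)=C/CC/C(C)=C/CC(C(=O)OCC)C(=O)OCC | intermediate
5 | 2-[(2E,6E)-3,7,11-trimethyldodeca-2,6,10-trien-1-yl]malonic acid (farnesylmalonic acid) | CC(C)=CCC/C(C)=C/CC/C(C)=C/CC(C(=O)O)C(=O)O | intermediate (not isolated)
6 | (4E,8E)-5,9,13-trimethyltetradeca-4,8,12-trienoic acid (farnesylacetic acid) | CC(C)=CCC/C(C)=C/CC/C(C)=C/CCC(=O)O | intermediate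
7 | ambreinolide, (5S,8R,9R,10S)-8α,13-epoxy-14,15,16-trinorlabdan-13-one | O=C1CC[C@H]2[C@](C)(O1)CC[C@H]3C(C)(C)CCC[C@]23C | intermediate
8 | methyl 14,15,16-trinorlabd-8-en-13-oate (5S,10S) | COC(=O)CCC1=C(C)CC[C@H]2C(C)(C)CCC[C@]12C | intermediate
9 | 14,15,16-trinorlabd-8-en-13-al (5S,10S) | O=CCCC1=C(C)CC[C@H]2C(C)(C)CCC[C@]12C | intermediate
10 | 15,16-dinorlabd-8-en-13-yne, (4aS,8aS)-5-(but-3-yn-1-yl)-1,1,4a,6-tetramethyl-1,2,3,4,4a,7,8,8a-octahydronaphthalene | C#CCCC1=C(C)CC[C@H]2C(C)(C)CCC[C@]12C | intermediate
11 | (Z)-3-methylpent-2-en-4-yn-1-ol | C#C/C(C)=C\CO | starting material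
12 | (Z)-5-bromo-3-methylpent-2-en-4-yn-1-ol | BrC#C/C(C)=C\CO | intermediate
13 | (Z)-5-bromo-3-methylpent-2-en-4-ynal (bromoenynal) | BrC#C/C(C)=C\C=O | intermediate (not isolated)
14 | (Z)-5-bromo-3-methylpent-2-en-4-ynoic acid | BrC#C/C(C)=C\C(=O)O | intermediate
15 | (Z)-5-(bromomethylene)-4-methylfuran-2(5H)-one | CC1=CC(=O)O/C1=C\Br | intermediate
16 | (Z)-4-methyl-5-{5-[(4aS,8aS)-2,5,5,8a-tetramethyl-3,4,4a,5,6,7,8,8a-octahydronaphthalen-1-yl]pent-2-yn-1-ylidene}furan-2(5H)-one | CC1=CC(=O)O/C1=C\C#CCCC1=C(C)CC[C@H]2C(C)(C)CCC[C@]12C | intermediate
17 | (Z)-5-{(E)-3-(hydroxymethyl)-5-[(4aS,8aS)-2,5,5,8a-tetramethyl-3,4,4a,5,6,7,8,8a-octahydronaphthalen-1-yl]pent-2-en-1-ylidene}-4-methylfuran-2(5H)-one | CC1=CC(=O)O/C1=C\C=C(\CO)CCC1=C(C)CC[C@H]2C(C)(C)CCC[C@]12C | target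

## Step count and risks

Total: 12 steps. Longest linear sequence: 9 steps (steps 1–7, 11 and 12, from 1 to 17). Steps 8–10 make fragment 15 from 11.

**Step 4 (key step).** The most likely failure is erosion of enantioface selectivity. The carboxylic acid of 6 can bind SnCl4 and act as an achiral proton source that starts a racemic background cyclisation. A second failure is loss of a proton after ring A has closed, which leaves monocyclic acids. The excess of preformed chiral acid at −78 °C is meant to counter the first. Recrystallisation of 7 is the intended means of raising optical purity if needed.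

The fallback keeps the bicyclisation but removes the acidic proton from the terminator. It sets out from 6 and returns at 7.
- 6 is reduced with LiAlH4 in Et2O to (4E,8E)-5,9,13-trimethyltetradeca-4,8,12-trien-1-ol F1.
- F1 is silylated with Et3SiCl and imidazole to its triethylsilyl ether F2.
- F2 is cyclised with the same type of chiral acid in toluene at −78 °C, followed by an achiral CF3CO2H–SnCl4 stage to complete ring closure. This is the established sequence for silyl ethers of polyprenols. The ether oxygen terminates at C8 with loss of silicon and gives 8α,13-epoxy-14,15,16-trinorlabdane F3.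
- The C13 methylene next to oxygen in F3 is oxidised with RuCl3 (cat.) and NaIO4 in CCl4/MeCN/H2O to the lactone 7.

**Step 12.** Three things may go wrong: loss of regiocontrol in the oxidative cyclisation (carbon delivered to C14 and not C13), oligomerisation of the enyne on zerovalent nickel, and attack of the low-valent metal on the dienyl lactone (C–O insertion or conjugate reduction).

The fallback builds the 13E alkene by syn carbocupration before any lactone is present. It sets out from 10, bypasses 16 and returns at 17.
- 10 is deprotonated with n-BuLi in THF at −78 °C and acylated with methyl chloroformate to methyl 16-norlabd-8-en-13-yn-15-oate F4.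
- Lithium bis[(methoxymethoxy)methyl]cuprate, made from tributyl[(methoxymethoxy)methyl]stannane, n-BuLi and CuBr·SMe2, adds syn to F4 at −78 °C. A cold proton quench gives methyl (13E)-16-(methoxymethoxy)labda-8,13-dien-15-oate F5.
- i-Bu2AlH reduces F5 to (13E)-16-(methoxymethoxy)labda-8,13-dien-15-ol F6.
- MnO2 oxidises F6 to (13E)-16-(methoxymethoxy)labda-8,13-dien-15-al F7.
- Ohira–Bestmann homologation of F7 gives (4aS,8aS)-5-{(E)-3-[(methoxymethoxy)methyl]hex-3-en-5-yn-1-yl}-1,1,4a,6-tetramethyl-1,2,3,4,4a,7,8,8a-octahydronaphthalene F8.
- F8 is coupled with (Z)-3-iodobut-2-enoic acid under PdCl2(PPh3)2, CuI and Et3N in MeCN. The coupled (2Z,6E)-7-[(methoxymethoxy)methyl]-3-methyl-9-[(4aS,8aS)-2,5,5,8a-tetramethyl-3,4,4a,5,6,7,8,8a-octahydronaphthalen-1-yl]nona-2,6-dien-4-ynoic acid F9 should lactonise in the flask (5-exo-dig, anti) to the 16-O-(methoxymethyl) ether of the target F10.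
- Dilute HCl in MeOH at 0 °C to rt removes the acetal and gives 17.

**Step 5.** The likely failure is incomplete funnelling of the alkene isomers, with Δ7 and exocyclic esters persisting. Under more forcing acid, backbone rearrangement through the C8 cation becomes a second risk.

The fallback changes both the order and the mechanism of dehydration. It sets out from 7 and returns at 10.
- 7 is reduced with i-Bu2AlH at −78 °C to the lactol 8α,13-epoxy-14,15,16-trinorlabdan-13-ol F11.
- F11 reacts through its open hydroxy aldehyde form under Ohira–Bestmann conditions to give 15,16-dinorlabd-13-yn-8α-ol F12.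
- The tertiary alcohol of F12 is dehydrated with PPh3 and I2 in CH2Cl2 at rt. This phosphonium-mediated elimination of tertiary decalinols favours the more substituted alkene and should give 10 without a long-lived free cation.

**Step 11.** Amine-induced decomposition or Z/E isomerisation of the bromomethylene butenolide may occur, as may oxidative homocoupling of the alkyne (Glaser coupling) in the presence of CuI.

The fallback is a base-free Stille coupling. It sets out from 10 and returns at 16.
- 10 is deprotonated with n-BuLi and stannylated with Bu3SnCl to tributyl(15,16-dinorlabd-8-en-13-yn-14-yl)stannane F13.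
- F13 is coupled with 15 under Pd(PPh3)4 in THF at rt to 40 °C without amine or copper salt to give 16.

## Further compounds

F1 | step 4 | (4E,8E)-5,9,13-trimethyltetradeca-4,8,12-trien-1-ol | CC(C)=CCC/C(C)=C/CC/C(C)=C/CCCO
F2 | step 4 | triethyl{[(4E,8E)-5,9,13-trimethyltetradeca-4,8,12-trien-1-yl]oxy}silane | CC(C)=CCC/C(C)=C/CC/C(C)=C/CCCO[Si](CC)(CC)CC
F3 | step 4 | (5S,8R,9R,10S)-8α,13-epoxy-14,15,16-trinorlabdane | C1CC[C@H]2[C@](C)(O1)CC[C@H]3C(C)(C)CCC[C@]23C
F4 | step 12 | methyl 16-norlabd-8-en-13-yn-15-oate | COC(=O)C#CCCC1=C(C)CC[C@H]2C(C)(C)CCC[C@]12C
F5 | step 12 | methyl (13E)-16-(methoxymethoxy)labda-8,13-dien-15-oate | COCOC/C(CCC1=C(C)CC[C@H]2C(C)(C)CCC[C@]12C)=C/C(=O)OC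
F6 | step 12 | (13E)-16-(methoxymethoxy)labda-8,13-dien-15-ol | COCOC/C(CCC1=C(C)CC[C@H]2C(C)(C)CCC[C@]12C)=C/CO
F7 | step 12 | (13E)-16-(methoxymethoxy)labda-8,13-dien-15-al | COCOC/C(CCC1=C(C)CC[C@H]2C(C)(C)CCC[C@]12C)=C/C=O
F8 | step 12 | (4aS,8aS)-5-{(E)-3-[(methoxymethoxy)methyl]hex-3-en-5-yn-1-yl}-1,1,4a,6-tetramethyl-1,2,3,4,4a,7,8,8a-octahydronaphthalene | C#C/C=C(/COCOC)CCC1=C(C)CC[C@H]2C(C)(C)CCC[C@]12C
F9 | step 12 | (2Z,6E)-7-[(methoxymethoxy)methyl]-3-methyl-9-[(4aS,8aS)-2,5,5,8a-tetramethyl-3,4,4a,5,6,7,8,8a-octahydronaphthalen-1-yl]nona-2,6-dien-4-ynoic acid (not isolated) | OC(=O)/C=C(C)\C#C/C=C(/COCOC)CCC1=C(C)CC[C@H]2C(C)(C)CCC[C@]12C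
F10 | step 12 | 16-O-(methoxymethyl) ether of 17 | CC1=CC(=O)O/C1=C\C=C(\COCOC)CCC1=C(C)CC[C@H]2C(C)(C)CCC[C@]12C
F11 | step 5 | 8α,13-epoxy-14,15,16-trinorlabdan-13-ol (lactol, anomer mixture) | OC1CC[C@H]2[C@](C)(O1)CC[C@H]3C(C)(C)CCC[C@]23C
F12 | step 5 | (5S,8R,9R,10S)-15,16-dinorlabd-13-yn-8α-ol | C#CCC[C@H]1[C@](C)(O)CC[C@H]2C(C)(C)CCC[C@]12C
F13 | step 11 | tributyl(15,16-dinorlabd-8-en-13-yn-14-yl)stannane | CCCC[Sn](CCCC)(CCCC)C#CCCC1=C(C)CC[C@H]2C(C)(C)CCC[C@]12C
A1 | alternative 1 | trans-fused 12-(tert-butyldimethylsilyloxy)-13,14,15,16-tetranorlabd-8-ene-6α-carbaldehyde | CC(C)(C)[Si](C)(C)OCCC1=C(C)C[C@H](C=O)[C@H]2C(C)(C)CCC[C@]12C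
A2 | alternative 1 | (2E,8E)-9-[2-(tert-butyldimethylsilyloxy)ethyl]-4,4,8,10-tetramethylundeca-2,8,10-trienal | C=C(C)/C(CCO[Si](C)(C)C(C)(C)C)=C(\C)CCCC(C)(C)/C=C/C=O
A3 | alternative 2 | 16-O-(tert-butyldimethylsilyl) ether of 17 | CC1=CC(=O)O/C1=C\C=C(\CO[Si](C)(C)C(C)(C)C)CCC1=C(C)CC[C@H]2C(C)(C)CCC[C@]12C
A4 | alternative 2 | (1Z,5E)-6-[(tert-butyldimethylsilyloxy)methyl]-1-iodo-2-methyl-8-[(4aS,8aS)-2,5,5,8a-tetramethyl-3,4,4a,5,6,7,8,8a-octahydronaphthalen-1-yl]octa-1,5-dien-3-one | I/C=C(C)\C(=O)C/C=C(/CO[Si](C)(C)C(C)(C)C)CCC1=C(C)CC[C@H]2C(C)(C)CCC[C@]12C
A5 | alternative 3 | (5S,10S,13E)-16-(tert-butyldimethylsilyloxy)-14-(trimethylsilyl)-15-norlabda-8,13-diene | C[Si](C)(C)/C=C(/CO[Si](C)(C)C(C)(C)C)CCC1=C(C)CC[C@H]2C(C)(C)CCC[C@]12C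
A6 | alternative 3 | (4aS,8aS)-2-bromo-5,5,8a-trimethyl-3,4,4a,5,6,7,8,8a-octahydronaphthalen-1-yl trifluoromethanesulfonate | O=S(=O)(OC1=C(Br)CC[C@H]2C(C)(C)CCC[C@]12C)C(F)(F)F
A7 | alternative 3 | 9-{(E)-3-[(tert-butyldimethylsilyloxy)methyl]-4-(trimethylsilyl)but-3-en-1-yl}-9-borabicyclo[3.3.1]nonane | C[Si](C)(C)/C=C(/CO[Si](C)(C)C(C)(C)C)CCB1C2CCCC1CCC2
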